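## Retrosynthetic overview

- **Rings (C5–C10 bond):** achiral, ten-membered germacrone 1 is the precursor of the bicyclic dienone 2. Rings A and B close together in one transannular event, and no ring is built afterwards.
- **C3–O and C4–O:** diol 3 comes from 2 by syn-dihydroxylation of the 3-ene.
- **C11–O (key step):** hydroperoxide 4, then triol 5, come from 3 by a singlet-oxygen ene reaction that also moves the double bond to C6=C7.
- **Acyl fragment:** tiglyl alcohol 6 gives epoxy alcohol 7 (both epoxide C–O bonds by asymmetric epoxidation), then epoxy acid 8.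
- **Ester C3–O, last:** 5 and 8 (as mixed anhydride 9) give target 10.

Assumption 1: the target is taken exactly as drawn, i.e. a (3R,4S,5R,10R) eudesmane core (3α-acyloxy, 4α-OH, 4β-Me, 5α-H, 10β-Me) carrying a (2S,3R)-2,3-dimethyloxirane-2-carboxylate, which is the epoxide of the E (tiglate) series.

Assumption 2: the catalyst for step 1 is defined as the enantiomer that delivers the (5R,10R) series.

Germacrone is a bulk crystalline isolate of zdravets (Geranium macrorrhizum) oil and is sold commercially.

## Route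

Step 1
Reactants: 1 germacrone, (3E,7E)-3,7-dimethyl-10-(propan-2-ylidene)cyclodeca-3,7-dien-1-one
Product: 2 (5R,10R)-eudesma-3,7(11)-dien-8-one
Conditions: imidodiphosphorimidate HN[P(=NSO2CF3)(O2C20H10Ar2)]2 (O2C20H10Ar2 = 3,3'-Ar2-1,1'-binaphthalene-2,2'-diolate, Ar = 3,5-(CF3)2C6H3; 2 mol %; the enantiomer that gives (5R,10R)-2), toluene, −40 °C
Reagents that add atoms: none
Why: Proposed new method: the confined, strongly acidic chiral acid protonates C1 of the 1(10)-alkene in one of the two rapidly interconverting mirror-image crossed conformers of achiral germacrone while C5 of the 4,5-alkene closes onto C10 in a chair-like transannular array (the E,E geometry fixes the trans ring fusion and the catalyst pocket fixes the absolute sense, so C5 and C10 are set together), and the ion-paired anion then removes the axial C3 proton of the eudesm-4-yl cation to give the 3-ene under kinetic control; the closest known reaction types are imidodiphosphorimidate-catalysed enantioselective proton-initiated polyene cyclisation and the racemic acid-induced germacrene-to-selinene transannular cyclisation.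

Step 2
Reactants: 2 (5R,10R)-eudesma-3,7(11)-dien-8-one
Product: 3 (3R,4S,5R,10R)-3,4-dihydroxyeudesm-7(11)-en-8-one
Conditions: OsO4 (2 mol %), N-methylmorpholine N-oxide (1.2 equiv), acetone/H2O 4:1, 0 °C → rt
Reagents that add atoms: N-methylmorpholine N-oxide, C[N+]1([O-])CCOCC1; water, O (both oxygens are passed on through catalytic OsO4, O=[Os](=O)(=O)=O)
Why: Upjohn syn-dihydroxylation, in which OsO4 takes the electron-rich trisubstituted 3-ene and leaves the electron-poor tetrasubstituted enone, adding from the α-face opposite the axial C10 methyl so that C3 (R, 3α-OH) and C4 (S, 4α-OH, 4β-Me) are set in one syn addition.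

Step 3
Reactants: 3 (3R,4S,5R,10R)-3,4-dihydroxyeudesm-7(11)-en-8-one
Product: 5 (3R,4S,5R,10R)-3,4,11-trihydroxyeudesm-6-en-8-one, via hydroperoxide 4 (not isolated)
Conditions: O2, hν (white LED), 5,10,15,20-tetraphenylporphyrin (1 mol %), CH2Cl2, 0 °C; then PPh3 (1.2 equiv), 0 °C → rt
Reagents that add atoms: dioxygen, O=O
Why: Schenck ene reaction, in which singlet oxygen bonds to the β-carbon C11 of the s-cis-locked isopropylidene ketone and takes the allylic hydrogen from C6, the branch geminal to the carbonyl (gem effect), so the double bond moves to C6=C7 in conjugation with C8=O; PPh3 reduces the hydroperoxide (or its cyclic peroxy hemiketal) to the tertiary alcohol, the s-trans endocyclic enone formed is inert to further singlet oxygen, and no stereocentre is made or touched.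

Step 4
Reactants: 6 (E)-2-methylbut-2-en-1-ol (tiglyl alcohol)
Product: 7 [(2R,3R)-2,3-dimethyloxiran-2-yl]methanol
Conditions: Ti(OiPr)4 (5 mol %), D-(−)-diethyl tartrate (6 mol %), t-BuOOH, 4 Å MS, CH2Cl2, −20 °C
Reagents that add atoms: tert-butyl hydroperoxide, CC(C)(C)OO
Why: Sharpless asymmetric epoxidation, in which the titanium tartrate complex delivers oxygen to one face of the E-trisubstituted allylic alcohol; D-(−)-tartrate gives the (2R,3R)-epoxy alcohol (mirror image of the (2S,3S) product that L-tartrate gives with E-allylic alcohols), setting both epoxide stereocentres.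

Step 5
Reactants: 7 [(2R,3R)-2,3-dimethyloxiran-2-yl]methanol
Product: 8 (2S,3R)-2,3-dimethyloxirane-2-carboxylic acid
Conditions: RuCl3 (2 mol %), NaIO4 (3 equiv), MeCN/EtOAc/H2O, 0 °C → rt
Reagents that add atoms: sodium periodate, [Na+].[O-]I(=O)(=O)=O (net oxygen donor, relayed by RuO4 and the aldehyde hydrate)
Why: Sharpless RuO4 oxidation takes the primary alcohol through the aldehyde hydrate to the acid without opening the trisubstituted epoxide; both stereocentres are untouched, and the C2 descriptor changes from R to S only because the CIP priorities change.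

Step 6
Reactants: 5 (3R,4S,5R,10R)-3,4,11-trihydroxyeudesm-6-en-8-one; 8 (2S,3R)-2,3-dimethyloxirane-2-carboxylic acid
Product: 10 (3R,4S,5R,10R)-4,11-dihydroxy-8-oxoeudesm-6-en-3-yl (2S,3R)-2,3-dimethyloxirane-2-carboxylate, via mixed anhydride 9 (not isolated)
Conditions: 8, 2,4,6-Cl3C6H2COCl, Et3N, toluene, rt, 1 h; then 5, DMAP (4-dimethylaminopyridine), toluene, rt → 40 °C
Reagents that add atoms: 2,4,6-trichlorobenzoyl chloride, O=C(Cl)c1c(Cl)cc(Cl)cc1Cl (its aroyl group is carried only by 9 and is not part of 10)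
Why: Yamaguchi esterification, in which DMAP transfers the aliphatic acyl group of the mixed anhydride to the only secondary hydroxyl (axial 3α-OH) while the two tertiary hydroxyls stay free; the mild, non-acidic conditions leave the epoxide, the enone and all stereocentres unchanged.

## Compound list

1 | germacrone, (3E,7E)-3,7-dimethyl-10-(propan-2-ylidene)cyclodeca-3,7-dien-1-one | C/C1=C\CC/C(C)=C/CC(=C(C)C)C(=O)C1 | starting material
2 | (5R,10R)-eudesma-3,7(11)-dien-8-one, i.e. (4aR,8aR)-5,8a-dimethyl-3-(propan-2-ylidene)-3,4,4a,7,8,8a-hexahydronaphthalen-2(1H)-one (5α-H, 10β-Me) | CC1=CCC[C@]2(C)CC(=O)C(=C(C)C)C[C@@H]12 | intermediate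
3 | (3R,4S,5R,10R)-3,4-dihydroxyeudesm-7(11)-en-8-one (3α,4α-diol, 4β-Me) | O[C@@H]1CC[C@]2(C)CC(=O)C(=C(C)C)C[C@H]2[C@]1(C)O | intermediate
4 | (3R,4S,5R,10R)-11-hydroperoxy-3,4-dihydroxyeudesm-6-en-8-one | O[C@@H]1CC[C@]2(C)CC(=O)C(C(C)(C)OO)=C[C@H]2[C@]1(C)O | intermediate (not isolated)
5 | (3R,4S,5R,10R)-3,4,11-trihydroxyeudesm-6-en-8-one | O[C@@H]1CC[C@]2(C)CC(=O)C(C(C)(C)O)=C[C@H]2[C@]1(C)O | intermediate
6 | (E)-2-methylbut-2-en-1-ol (tiglyl alcohol) | C/C=C(\C)CO | starting material
7 | [(2R,3R)-2,3-dimethyloxiran-2-yl]methanol | C[C@H]1O[C@]1(C)CO | intermediate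
8 | (2S,3R)-2,3-dimethyloxirane-2-carboxylic acid | C[C@H]1O[C@]1(C)C(=O)O | intermediate
9 | (2S,3R)-2,3-dimethyloxirane-2-carboxylic 2,4,6-trichlorobenzoic anhydride | C[C@H]1O[C@]1(C)C(=O)OC(=O)c1c(Cl)cc(Cl)cc1Cl | intermediate (not isolated)
10 | (3R,4S,5R,10R)-4,11-dihydroxy-8-oxoeudesm-6-en-3-yl (2S,3R)-2,3-dimethyloxirane-2-carboxylate (CNP0272928.1) | C[C@H]1O[C@]1(C)C(=O)O[C@@H]1CC[C@]2(C)CC(=O)C(C(C)(C)O)=C[C@H]2[C@]1(C)O | target

## Step count and risks

Total step count: 6. Longest linear sequence: 4 steps (1 → 2 → 3 → 5 → 10; steps 1, 2, 3 and 6).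

**Step 1 (the proposed new cyclisation).** The risks are low enantioselectivity and termination to the 4(15)- or 4-ene instead of the 3-ene. The fallback uses known chemistry only. It sets out from 1, which is cyclised with achiral p-toluenesulfonic acid (TsOH·H2O, 10 mol %, CH2Cl2, 0 °C; the ordinary acid-induced germacrene-to-selinene cyclisation). The 3-ene is separated from its double-bond isomers on AgNO3-impregnated silica, giving 2 as a 1:1 mixture with its enantiomer (5S,10S)-eudesma-3,7(11)-dien-8-one F1. Steps 2 and 3 are run unchanged on the racemate, which carries the mirror-image series along as (3S,4R,5S,10S)-3,4-dihydroxyeudesm-7(11)-en-8-one F2, (3S,4R,5S,10S)-11-hydroperoxy-3,4-dihydroxyeudesm-6-en-8-one F3 (not isolated) and (3S,4R,5S,10S)-3,4,11-trihydroxyeudesm-6-en-8-one F4. Step 6 with enantiopure 8 then gives 10 together with the diastereomer (3S,4R,5S,10S)-4,11-dihydroxy-8-oxoeudesm-6-en-3-yl (2S,3R)-2,3-dimethyloxirane-2-carboxylate F5. This is removed by chromatography or preparative HPLC, so the fallback comes back to the route at 10 as a single enantiomer, with at most half of the material.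

**Step 3 (singlet-oxygen ene).** The risks are slow reaction of the enone and competing hydrogen abstraction from the isopropylidene methyls. The fallback sets out from 2 and comes back at 5. The enone of 2 is epoxidised with H2O2/NaOH in MeOH (Weitz–Scheffer) to (5R,10R)-7,11-epoxyeudesm-3-en-8-one F6. SmI2 in THF/MeOH at −78 °C opens the α,β-epoxy ketone reductively to the aldol-type (5R,10R)-11-hydroxyeudesm-3-en-8-one F7 (C7 epimers, which do not matter). IBX (2-iodoxybenzoic acid) in DMSO at 70 °C dehydrogenates the ketone; this can only go towards C6–C7 because C10 is quaternary, and gives (5R,10R)-11-hydroxyeudesma-3,6-dien-8-one F8. Dihydroxylation of the 3-ene from the α-face under the conditions of step 2 (OsO4 cat., N-methylmorpholine N-oxide) then gives 5.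

**Step 6 (esterification).** The risk is that a hindered axial alcohol next to a quaternary carbon must be joined to an α-quaternary epoxy acid. The fallback sets out from 5 and comes back at 10. The alcohol is acylated with the small, planar (E)-2-methylbut-2-enoyl chloride (tigloyl chloride; pyridine, DMAP, CH2Cl2) to give the tiglate (3R,4S,5R,10R)-4,11-dihydroxy-8-oxoeudesm-6-en-3-yl (E)-2-methylbut-2-enoate F9. The epoxide is then built on the ester with the chiral dioxirane generated from KHSO5 (2KHSO5·KHSO4·K2SO4) and the D-fructose-derived ketone 4,5-di-O-acetyl-1,2-O-isopropylidene-β-D-erythro-2,3-hexodiulo-2,6-pyranose (MeCN/aqueous NaHCO3, 0 °C). This reagent class epoxidises E-α,β-unsaturated esters on the face that leads to the (2S,3R) glycidate, and the more hindered, ketone-conjugated C6=C7 bond is expected to react more slowly. The minor epoxide diastereomer is removed by chromatography to give 10.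

## Further compounds

F1 | step 1 | (5S,10S)-eudesma-3,7(11)-dien-8-one | CC1=CCC[C@@]2(C)CC(=O)C(=C(C)C)C[C@H]12
F2 | step 1 | (3S,4R,5S,10S)-3,4-dihydroxyeudesm-7(11)-en-8-one | O[C@H]1CC[C@@]2(C)CC(=O)C(=C(C)C)C[C@@H]2[C@@]1(C)O
F3 | step 1 | (3S,4R,5S,10S)-11-hydroperoxy-3,4-dihydroxyeudesm-6-en-8-one | O[C@H]1CC[C@@]2(C)CC(=O)C(C(C)(C)OO)=C[C@@H]2[C@@]1(C)O
F4 | step 1 | (3S,4R,5S,10S)-3,4,11-trihydroxyeudesm-6-en-8-one | O[C@H]1CC[C@@]2(C)CC(=O)C(C(C)(C)O)=C[C@@H]2[C@@]1(C)O
F5 | step 1 | (3S,4R,5S,10S)-4,11-dihydroxy-8-oxoeudesm-6-en-3-yl (2S,3R)-2,3-dimethyloxirane-2-carboxylate | C[C@H]1O[C@]1(C)C(=O)O[C@H]1CC[C@@]2(C)CC(=O)C(C(C)(C)O)=C[C@@H]2[C@@]1(C)O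
F6 | step 3 | (5R,10R)-7,11-epoxyeudesm-3-en-8-one (C7 configuration not specified) | CC1=CCC[C@]2(C)CC(=O)C3(OC3(C)C)C[C@@H]12
F7 | step 3 | (5R,10R)-11-hydroxyeudesm-3-en-8-one (C7 epimers) | CC1=CCC[C@]2(C)CC(=O)C(C(C)(C)O)C[C@@H]12
F8 | step 3 | (5R,10R)-11-hydroxyeudesma-3,6-dien-8-one | CC1=CCC[C@]2(C)CC(=O)C(C(C)(C)O)=C[C@@H]12
F9 | step 6 | (3R,4S,5R,10R)-4,11-dihydroxy-8-oxoeudesm-6-en-3-yl (E)-2-methylbut-2-enoate | C/C=C(\C)C(=O)O[C@@H]1CC[C@]2(C)CC(=O)C(C(C)(C)O)=C[C@H]2[C@]1(C)O
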